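- Substrate and target meet slowly in these flasks, and we want to know what that slowness costs.

common to all: time 2.0 min
- birch: substrate 0.25 M
- ash: substrate 0.50 M
- larch: substrate 1.0 M

    substrate → side product A (k1 = 0.0116 s⁻¹)
    substrate → side product B (k2 = 0.00474 s⁻¹)
    substrate → target (k3 = 0.0311 s⁻¹)
    substrate + target → side product C (k4 = 0.0337 M⁻¹ s⁻¹)

- percentages count the substrate that a species holds: one side product C counts as two
- "hardly changes" means that all values lie within two and a half points (for a concentration: within two and a half percent of the largest)
- run time (birch): 2.0 min

* [target] at the end for birch, ash, larch, in this order
* how that number moves from the first to the last of them (hardly changes / falls, then rises / rises, then falls / falls all the way / rises all the way)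

- In birch, target facing substrate as charged has a half-life of 1.37 min, which is longer than the 0.371 min of substrate on its way to target. In ash, with twice the charge, that first half-life shrinks to 0.686 min.
- Target's half-life changes with the charge, while that of substrate on its way to target does not, so we look for a comparison in which the charge plays no part. Target is made at a rate proportional to [substrate] and destroyed at a rate also proportional to [substrate], so [substrate] cancels from their ratio.
- That ratio of loss to gain is therefore [target] divided by the break-even concentration, the [target] at which target's loss equals its gain, 0.923 M.
- The three first-order steps by themselves leave 0.337% of the substrate after 2.0 min, in birch and ash alike, so we reckon each flask as finished.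
- At the start, a share of 65.6% of the substrate used goes to target; this is the selectivity. Applied to the charge, that share gives 0.164 M in birch, 0.328 M in ash and 0.656 M in larch.
- Set against the break-even concentration, these give final ratios of about 0.178 in birch and 0.355 in ash. The ratio climbs from zero, so we take off half of it as the average loss.
- Our reckoning gives 0.149 M in birch, 0.270 M in ash and 0.423 M in larch. It rises from flask to flask, since larch's 0.656 M stays below the break-even concentration.
- The forecast is lower for birch and ash, at 0.143 M, 0.255 M and 0.421 M, and also says rises all the way. Its route was this: “Time can therefore be eliminated by dividing the two rate equations”.
- The flasks end at 0.143 M, 0.255 M and 0.421 M, so [target] rises all the way, though ash holds only 1.78 times birch's amount. Dividing these [target] values by the break-even concentration, loss ran at 0.155 of gain at the end of birch and at 0.276 of gain at the end of ash. After 2.00 min, side product C holds 9.91% of the substrate charged in birch and 17.4% in ash.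

Its constants were set for the occasion; what happens was integrated by code.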